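**Retrosynthetic overview** (azulene numbering: five-membered ring C1–C2–C3–C3a–C8a, seven-membered ring C3a–C4–C5–C6–C7–C8–C8a)

1. Late steps: O4 aroylation, C6–CH3 from C6–CO2Me, C4–OH from a C4 ketone by hydride delivered from the C3 hydroxyl.
2. The five-membered ring is opened at C3–C3a (aldol retron: C3 carbinol β to the C4 carbonyl). This leaves a cycloheptadiene with a 4-methyl-3-oxopentyl chain on C8a.
3. Enabling feature: in that seven-membered ring the C4 oxygen (as enol ether C3a=C4) and the C6=C7 alkene form a 1,4-diene around C5H2, with the C8 carbinol and quaternary C8a between them. This is the product pattern of a cis-divinylcyclopropane Cope shift, so cutting C5–C6 and C8–C8a gives an acyclic 2-ethoxy-1,3-diene and a vinylcarbenoid that carries C8 as a boronate.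
4. Ring order: temporary cyclopropane (C4–C5–C6), then the seven-membered ring (step 6), then the five-membered ring (step 9).
5. Stereocontrol: C8 and C8a by a chiral dirhodium catalyst and the boat Cope shift; C3 and C3a together in the aldol closure; C4 by the directed reduction.

Key step: step 6

Remark on the chemistry: the catalyst antipode Rh2(S-DOSP)4 is chosen on the empirical model for these prolinate catalysts, assuming the alkenyl group of the enol ether sits cis to the carbenoid's vinyl group; if the cycloadduct proves to be the mirror-image series, Rh2(R-DOSP)4 is used instead.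

Step 1
Reactants: 1 ethyl vinyl ether; 2 methacrolein
Product: 4 2-ethoxy-4-methylpenta-1,4-dien-3-ol, via (1-ethoxyethenyl)lithium 3 (not isolated)
Conditions: tBuLi, THF, −78 → 0 °C; then 2, −78 °C; aq. NH4Cl
Reagents that add atoms: none
Why: α-Lithiation of the vinyl ether and 1,2-addition of the hard vinyllithium to the enal carbonyl should give the bis-allylic carbinol, whose stereocenter is left uncontrolled because step 2 destroys it.

Step 2
Reactants: 4 2-ethoxy-4-methylpenta-1,4-dien-3-ol; 5 N,N-dimethylacetamide dimethyl acetal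
Product: 6 (4E)-6-ethoxy-N,N,4-trimethylhepta-4,6-dienamide
Conditions: xylene, 140 °C, MeOH distilled off
Reagents that add atoms: none
Why: Eschenmoser–Claisen rearrangement, in which the ketene N,O-acetal formed in situ should shift through the methallyl arm (the ethoxy-bearing arm is slowed by the alkoxy group on its central carbon) via a chair with the ethoxyvinyl group equatorial, giving the E trisubstituted alkene under acid-free conditions that spare the enol ether.

Step 3
Reactants: 6 (4E)-6-ethoxy-N,N,4-trimethylhepta-4,6-dienamide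
Product: 8 (6E)-8-ethoxy-2,6-dimethylnona-6,8-dien-3-one, via lithium hemiaminal alkoxide 7 (not isolated)
Conditions: iPrLi, Et2O/THF, −78 °C; aq. NH4Cl
Reagents that add atoms: isopropyllithium, CC(C)[Li]
Why: Addition of the alkyllithium to the tertiary amide gives a tetrahedral lithium alkoxide that collapses to the ketone only on work-up, so a second addition should not occur and no stereocenter is formed.

Step 4
Reactants: 9 methyl but-3-enoate; 10 vinylboronic acid pinacol ester
Product: 11 methyl (3E)-4-(4,4,5,5-tetramethyl-1,3,2-dioxaborolan-2-yl)but-3-enoate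
Conditions: second-generation Grubbs catalyst (2 mol %), CH2Cl2, 40 °C
Reagents that add atoms: none
Why: Olefin cross-metathesis of a terminal alkene with the vinylboronate, a pairing that should give the E alkenylboronate with loss of ethene.

Step 5
Reactants: 11 methyl (3E)-4-(4,4,5,5-tetramethyl-1,3,2-dioxaborolan-2-yl)but-3-enoate
Product: 12 methyl (3E)-2-diazo-4-(4,4,5,5-tetramethyl-1,3,2-dioxaborolan-2-yl)but-3-enoate
Conditions: 4-acetamidobenzenesulfonyl azide, DBU, MeCN, 0 °C
Reagents that add atoms: 4-acetamidobenzenesulfonyl azide, CC(=O)Nc1ccc(cc1)S(=O)(=O)N=[N+]=[N-]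
Why: Regitz diazo transfer to the dienolate of the β,γ-unsaturated ester should give the vinyldiazoacetate with the E geometry retained.

Step 6
Reactants: 8 (6E)-8-ethoxy-2,6-dimethylnona-6,8-dien-3-one; 12 methyl (3E)-2-diazo-4-(4,4,5,5-tetramethyl-1,3,2-dioxaborolan-2-yl)but-3-enoate
Product: 14 methyl (3R,4R)-6-ethoxy-4-methyl-4-(4-methyl-3-oxopentyl)-3-(4,4,5,5-tetramethyl-1,3,2-dioxaborolan-2-yl)cyclohepta-1,5-diene-1-carboxylate, via cis-divinylcyclopropane 13 (not isolated)
Conditions: Rh2(S-DOSP)4 (1 mol %), hexane, −20 → 23 °C (12 added over 2 h to 8, 1.5 equiv); then 50 °C, 1 h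
Reagents that add atoms: none
Why: The dirhodium carbenoid from 12 should add to the terminal, most electron-rich C=C of 8 (the 2-ethoxy enol ether; the trisubstituted alkene is too hindered and the ketone is a poor partner) to give cis-divinylcyclopropane 13, whose vicinal donor (OEt) and acceptor (ester) weaken the ring bond that the following shift breaks. The closest known reaction type is the rhodium-catalysed tandem cyclopropanation/Cope rearrangement (formal (4+3) cycloaddition) of vinyldiazoacetates with 1,3-dienes, including 2-oxygenated dienes. Ring closures: the three-membered ring by (2+1) carbene addition, then the seven-membered ring by a (3,3)-sigmatropic divinylcyclopropane shift through a boat transition state, which cleaves the temporary C4–C6 bond (azulene numbering) and forms C8–C8a after C5–C6 was formed in the cyclopropanation. Stereocenters: the boat transmits both alkene geometries, so the boron at C8 (E substituent of the vinyl terminus) should end anti to the C8a methyl (Z substituent of the diene terminus), and the absolute sense should come from the chiral prolinate ligands choosing the face of the enol ether in the cyclopropanation. Selectivities needed are carbenoid rather than vinylogous reactivity, secured by the E boryl group blocking the vinyl terminus and by the hydrocarbon solvent, and cis-divinyl geometry, expected because the alkenyl group of the enol ether takes the position cis to the carbenoid's vinyl group, with any trans isomer able to equilibrate through the weak donor–acceptor bond on warming.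

Step 7
Reactants: 14 methyl (3R,4R)-6-ethoxy-4-methyl-4-(4-methyl-3-oxopentyl)-3-(4,4,5,5-tetramethyl-1,3,2-dioxaborolan-2-yl)cyclohepta-1,5-diene-1-carboxylate
Product: 15 methyl (3R,4S)-6-ethoxy-3-hydroxy-4-methyl-4-(4-methyl-3-oxopentyl)cyclohepta-1,5-diene-1-carboxylate
Conditions: NaBO3·4H2O, THF/H2O (1:1), 23 °C
Reagents that add atoms: sodium perborate tetrahydrate (NaBO3·4H2O), [Na+].[O-]OB=O.O.O.O.O
Why: Boronate oxidation, in which the carbon migrates from boron to oxygen with retention, should turn the allylic C–B bond into C–OH without allylic transposition and without touching the ketone, enol ether or enoate.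

Step 8
Reactants: 15 methyl (3R,4S)-6-ethoxy-3-hydroxy-4-methyl-4-(4-methyl-3-oxopentyl)cyclohepta-1,5-diene-1-carboxylate
Product: 16 methyl (3R,4S)-3-(tert-butyldimethylsilyloxy)-6-ethoxy-4-methyl-4-(4-methyl-3-oxopentyl)cyclohepta-1,5-diene-1-carboxylate
Conditions: TBSCl, imidazole, DMAP (cat.), DMF, 40 °C
Reagents that add atoms: tert-butyldimethylsilyl chloride, CC(C)(C)[Si](C)(C)Cl
Why: Silylation of the only hydroxyl group under base-only conditions, so that no Lewis acid triggers early cyclization of the enol ether onto the ketone.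

Step 9
Reactants: 16 methyl (3R,4S)-3-(tert-butyldimethylsilyloxy)-6-ethoxy-4-methyl-4-(4-methyl-3-oxopentyl)cyclohepta-1,5-diene-1-carboxylate
Product: 17 methyl (3R,3aR,8R,8aS)-8-(tert-butyldimethylsilyloxy)-3-hydroxy-8a-methyl-4-oxo-3-(propan-2-yl)-1,2,3,3a,4,5,8,8a-octahydroazulene-6-carboxylate
Conditions: TiCl4 (1.1 equiv), CH2Cl2, −78 °C; then aq. NaHCO3, −78 → 0 °C; used at once in step 10
Reagents that add atoms: water, O
Why: Lewis-acid aldol addition of the ring enol ether to the side-chain ketone (Mukaiyama/Prins type, 5-exo attack by the enol ether carbon) should close the five-membered ring with the tethered carbonyl reaching C3a on the convex face anti to C8 (trans fusion), the titanium-bound oxygen turned toward the developing oxocarbenium at C4 and the isopropyl group away from it (C3–OH cis to C4), the chelated aldolate also being the expected thermodynamic isomer, and aqueous work-up hydrolysing the O-ethyl oxocarbenium to the C4 ketone.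

Step 10
Reactants: 17 methyl (3R,3aR,8R,8aS)-8-(tert-butyldimethylsilyloxy)-3-hydroxy-8a-methyl-4-oxo-3-(propan-2-yl)-1,2,3,3a,4,5,8,8a-octahydroazulene-6-carboxylate
Product: 18 methyl (3R,3aS,4S,8R,8aS)-8-(tert-butyldimethylsilyloxy)-3,4-dihydroxy-8a-methyl-3-(propan-2-yl)-1,2,3,3a,4,5,8,8a-octahydroazulene-6-carboxylate
Conditions: Me4NBH(OAc)3, MeCN/AcOH (1:1), −20 °C
Reagents that add atoms: none
Why: Evans–Saksena reduction, in which the C3 alkoxyborohydride should deliver hydride to C4 intramolecularly through the one chair that the trans ring fusion allows (C4 oxygen axial, C5 equatorial), placing the new hydrogen anti to H3a and giving the 1,3-anti diol with the C4 hydroxyl on the face of H3a.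

Step 11
Reactants: 18 methyl (3R,3aS,4S,8R,8aS)-8-(tert-butyldimethylsilyloxy)-3,4-dihydroxy-8a-methyl-3-(propan-2-yl)-1,2,3,3a,4,5,8,8a-octahydroazulene-6-carboxylate
Product: 19 (3R,3aS,4S,8R,8aS)-8-(tert-butyldimethylsilyloxy)-6-(hydroxymethyl)-8a-methyl-3-(propan-2-yl)-1,2,3,3a,4,5,8,8a-octahydroazulene-3,4-diol
Conditions: iBu2AlH (5 equiv), CH2Cl2, −78 → −40 °C; aq. Rochelle salt
Reagents that add atoms: none
Why: 1,2-Reduction of the conjugated ester to the allylic alcohol, the free hydroxyls being carried as aluminium alkoxides and the silyl ether being inert.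

Step 12
Reactants: 19 (3R,3aS,4S,8R,8aS)-8-(tert-butyldimethylsilyloxy)-6-(hydroxymethyl)-8a-methyl-3-(propan-2-yl)-1,2,3,3a,4,5,8,8a-octahydroazulene-3,4-diol
Product: 21 (3R,3aS,4S,8R,8aS)-8-(tert-butyldimethylsilyloxy)-6,8a-dimethyl-3-(propan-2-yl)-1,2,3,3a,4,5,8,8a-octahydroazulene-3,4-diol, via pyridinium allyl sulfate 20 (not isolated)
Conditions: SO3·pyridine (1.1 equiv), THF, −20 → 0 °C; then LiAlH4, 0 → 23 °C
Reagents that add atoms: none
Why: The primary allylic alcohol should be sulfated much faster than the hindered secondary and tertiary ones, and hydride should displace the allylic sulfate at the primary carbon (sulfate ester/hydride deoxygenation of allylic alcohols) without moving the ring alkene.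

Step 13
Reactants: 21 (3R,3aS,4S,8R,8aS)-8-(tert-butyldimethylsilyloxy)-6,8a-dimethyl-3-(propan-2-yl)-1,2,3,3a,4,5,8,8a-octahydroazulene-3,4-diol; 22 4-methoxybenzoyl chloride
Product: 23 (3R,3aS,4S,8R,8aS)-8-(tert-butyldimethylsilyloxy)-3-hydroxy-6,8a-dimethyl-3-(propan-2-yl)-1,2,3,3a,4,5,8,8a-octahydroazulen-4-yl 4-methoxybenzoate
Conditions: pyridine, DMAP (cat.), CH2Cl2, 0 → 23 °C
Reagents that add atoms: none
Why: Acylation of the secondary C4 hydroxyl, the tertiary C3 hydroxyl being unreactive under these conditions and the C8 hydroxyl being masked.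

Step 14
Reactants: 23 (3R,3aS,4S,8R,8aS)-8-(tert-butyldimethylsilyloxy)-3-hydroxy-6,8a-dimethyl-3-(propan-2-yl)-1,2,3,3a,4,5,8,8a-octahydroazulen-4-yl 4-methoxybenzoate
Product: 24 (3R,3aS,4S,8R,8aS)-3,8-dihydroxy-6,8a-dimethyl-3-(propan-2-yl)-1,2,3,3a,4,5,8,8a-octahydroazulen-4-yl 4-methoxybenzoate
Conditions: HF·pyridine, pyridine, THF, 0 → 23 °C
Reagents that add atoms: none
Why: Buffered fluoride cleavage of the silyl ether should free the C8 hydroxyl while leaving the ester and the allylic alcohol intact.

**Compound list**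

1 | ethyl vinyl ether | C=COCC | starting material
2 | methacrolein (2-methylprop-2-enal) | CC(=C)C=O | starting material
3 | (1-ethoxyethenyl)lithium | [Li]C(=C)OCC | intermediate (not isolated)
4 | 2-ethoxy-4-methylpenta-1,4-dien-3-ol (racemic) | C=C(OCC)C(O)C(C)=C | intermediate
5 | N,N-dimethylacetamide dimethyl acetal (1,1-dimethoxy-N,N-dimethylethan-1-amine) | COC(C)(OC)N(C)C | starting material
6 | (4E)-6-ethoxy-N,N,4-trimethylhepta-4,6-dienamide | CN(C)C(=O)CC/C(C)=C/C(=C)OCC | intermediate
7 | lithium (6E)-3-(dimethylamino)-8-ethoxy-2,6-dimethylnona-6,8-dien-3-olate | CC(C)C([O-])(N(C)C)CC/C(C)=C/C(=C)OCC.[Li+] | intermediate (not isolated)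
8 | (6E)-8-ethoxy-2,6-dimethylnona-6,8-dien-3-one | CC(C)C(=O)CC/C(C)=C/C(=C)OCC | intermediate
9 | methyl but-3-enoate | COC(=O)CC=C | starting material
10 | vinylboronic acid pinacol ester (4,4,5,5-tetramethyl-2-vinyl-1,3,2-dioxaborolane) | C=CB1OC(C)(C)C(C)(C)O1 | starting material
11 | methyl (3E)-4-(4,4,5,5-tetramethyl-1,3,2-dioxaborolan-2-yl)but-3-enoate | COC(=O)C/C=C/B1OC(C)(C)C(C)(C)O1 | intermediate
12 | methyl (3E)-2-diazo-4-(4,4,5,5-tetramethyl-1,3,2-dioxaborolan-2-yl)but-3-enoate | COC(=O)C(=[N+]=[N-])/C=C/B1OC(C)(C)C(C)(C)O1 | intermediate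
13 | methyl (1S,2R)-2-ethoxy-2-[(1E)-2,6-dimethyl-5-oxohept-1-en-1-yl]-1-[(E)-2-(4,4,5,5-tetramethyl-1,3,2-dioxaborolan-2-yl)ethenyl]cyclopropane-1-carboxylate (vinyl and alkenyl groups cis) | COC(=O)[C@]1(/C=C/B2OC(C)(C)C(C)(C)O2)C[C@@]1(OCC)/C=C(\C)CCC(=O)C(C)C | intermediate (not isolated)
14 | methyl (3R,4R)-6-ethoxy-4-methyl-4-(4-methyl-3-oxopentyl)-3-(4,4,5,5-tetramethyl-1,3,2-dioxaborolan-2-yl)cyclohepta-1,5-diene-1-carboxylate (boron anti to the ring methyl) | CCOC1=C[C@](C)(CCC(=O)C(C)C)[C@H](B2OC(C)(C)C(C)(C)O2)C=C(C(=O)OC)C1 | intermediate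
15 | methyl (3R,4S)-6-ethoxy-3-hydroxy-4-methyl-4-(4-methyl-3-oxopentyl)cyclohepta-1,5-diene-1-carboxylate | CCOC1=C[C@](C)(CCC(=O)C(C)C)[C@H](O)C=C(C(=O)OC)C1 | intermediate
16 | methyl (3R,4S)-3-(tert-butyldimethylsilyloxy)-6-ethoxy-4-methyl-4-(4-methyl-3-oxopentyl)cyclohepta-1,5-diene-1-carboxylate | CCOC1=C[C@](C)(CCC(=O)C(C)C)[C@H](O[Si](C)(C)C(C)(C)C)C=C(C(=O)OC)C1 | intermediate
17 | methyl (3R,3aR,8R,8aS)-8-(tert-butyldimethylsilyloxy)-3-hydroxy-8a-methyl-4-oxo-3-(propan-2-yl)-1,2,3,3a,4,5,8,8a-octahydroazulene-6-carboxylate (trans-fused; C3–OH cis to C4) | O=C2CC(C(=O)OC)=C[C@@H](O[Si](C)(C)C(C)(C)C)[C@@]3(C)CC[C@@](O)(C(C)C)[C@H]23 | intermediate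
18 | methyl (3R,3aS,4S,8R,8aS)-8-(tert-butyldimethylsilyloxy)-3,4-dihydroxy-8a-methyl-3-(propan-2-yl)-1,2,3,3a,4,5,8,8a-octahydroazulene-6-carboxylate | O[C@H]2CC(C(=O)OC)=C[C@@H](O[Si](C)(C)C(C)(C)C)[C@@]3(C)CC[C@@](O)(C(C)C)[C@H]23 | intermediate
19 | (3R,3aS,4S,8R,8aS)-8-(tert-butyldimethylsilyloxy)-6-(hydroxymethyl)-8a-methyl-3-(propan-2-yl)-1,2,3,3a,4,5,8,8a-octahydroazulene-3,4-diol | O[C@H]2CC(CO)=C[C@@H](O[Si](C)(C)C(C)(C)C)[C@@]3(C)CC[C@@](O)(C(C)C)[C@H]23 | intermediate
20 | pyridinium [(3R,3aS,4S,8R,8aS)-8-(tert-butyldimethylsilyloxy)-3,4-dihydroxy-8a-methyl-3-(propan-2-yl)-1,2,3,3a,4,5,8,8a-octahydroazulen-6-yl]methyl sulfate | O[C@H]2CC(COS(=O)(=O)[O-])=C[C@@H](O[Si](C)(C)C(C)(C)C)[C@@]3(C)CC[C@@](O)(C(C)C)[C@H]23.c1cc[nH+]cc1 | intermediate (not isolated)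
21 | (3R,3aS,4S,8R,8aS)-8-(tert-butyldimethylsilyloxy)-6,8a-dimethyl-3-(propan-2-yl)-1,2,3,3a,4,5,8,8a-octahydroazulene-3,4-diol | O[C@H]2CC(C)=C[C@@H](O[Si](C)(C)C(C)(C)C)[C@@]3(C)CC[C@@](O)(C(C)C)[C@H]23 | intermediate
22 | 4-methoxybenzoyl chloride | COc1ccc(cc1)C(Cl)=O | starting material
23 | (3R,3aS,4S,8R,8aS)-8-(tert-butyldimethylsilyloxy)-3-hydroxy-6,8a-dimethyl-3-(propan-2-yl)-1,2,3,3a,4,5,8,8a-octahydroazulen-4-yl 4-methoxybenzoate | COc1ccc(C(=O)O[C@H]2CC(C)=C[C@@H](O[Si](C)(C)C(C)(C)C)[C@@]3(C)CC[C@@](O)(C(C)C)[C@H]23)cc1 | intermediate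
24 | (3R,3aS,4S,8R,8aS)-3,8-dihydroxy-6,8a-dimethyl-3-(propan-2-yl)-1,2,3,3a,4,5,8,8a-octahydroazulen-4-yl 4-methoxybenzoate | COc1ccc(C(=O)O[C@H]2CC(C)=C[C@@H](O)[C@@]3(C)CC[C@@](O)(C(C)C)[C@H]23)cc1 | target

**Totals**

Total step count: 14. Longest linear sequence: 12 steps (steps 1–3, then 6–14); steps 4 and 5 form the short branch.

**Steps most likely to fail**

Step 6 (key step). The carbenoid may be attacked at its vinyl terminus, or the donor–acceptor cyclopropane may open to a zwitterion that closes to five-membered rings. The cyclopropanation may also give the trans-divinyl isomer or poor face control, and the allylic boronate may undergo a 1,3-boryl shift or protodeboronation. Fallback, setting out from 8 and coming back at 16: put oxygen instead of boron on the carbenoid. Methyl diazoacetate and (tert-butyldimethylsilyloxy)acetaldehyde (DBU cat., MeCN) should give methyl 4-(tert-butyldimethylsilyloxy)-2-diazo-3-hydroxybutanoate F1. Dehydration (POCl3, Et3N, CH2Cl2, 0 °C) should give methyl (3E)-4-(tert-butyldimethylsilyloxy)-2-diazobut-3-enoate F2. The same Rh2(S-DOSP)4-catalysed cyclopropanation/Cope sequence with 8, through methyl (1S,2R)-1-[(E)-2-(tert-butyldimethylsilyloxy)ethenyl]-2-ethoxy-2-[(1E)-2,6-dimethyl-5-oxohept-1-en-1-yl]cyclopropane-1-carboxylate F3, would then deliver 16 directly, so steps 7 and 8 are not needed.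

Step 9. The O-ethyl oxocarbenium may lose a proton instead of being hydrolysed, giving a dienyl ether and then migration of the C6=C7 alkene into conjugation with the C4 ketone. The ring may also close on the other face (cis fusion), or the hindered ketone may not react. Fallback, setting out from 16 and coming back at 17: hydrolyse the enol ether (oxalic acid on wet silica gel, CH2Cl2) to methyl (3R,4S)-3-(tert-butyldimethylsilyloxy)-4-methyl-4-(4-methyl-3-oxopentyl)-6-oxocyclohept-1-ene-1-carboxylate F4. Then close the ring by an amine-catalysed (enamine) intramolecular aldol addition (pyrrolidine/AcOH or proline, DMSO, 23 °C), which should select the five-membered closure by ring size and stop at the tertiary ketol as in the Hajos–Parrish reaction.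

Step 12. The C4 hydroxyl may be sulfated as well, or hydride may attack with allylic shift to give an exocyclic methylene. Fallback, setting out from 19 and coming back at 21: use chloride instead of sulfate. Corey–Kim chlorination (NCS, Me2S, CH2Cl2, −20 °C), selective for the allylic alcohol, should give (3R,3aS,4S,8R,8aS)-8-(tert-butyldimethylsilyloxy)-6-(chloromethyl)-8a-methyl-3-(propan-2-yl)-1,2,3,3a,4,5,8,8a-octahydroazulene-3,4-diol F5, which LiBHEt3 (THF, 0 °C) should reduce to 21.

**Further compounds**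

F1 | step 6 | methyl 4-(tert-butyldimethylsilyloxy)-2-diazo-3-hydroxybutanoate (racemic) | COC(=O)C(=[N+]=[N-])C(O)CO[Si](C)(C)C(C)(C)C
F2 | step 6 | methyl (3E)-4-(tert-butyldimethylsilyloxy)-2-diazobut-3-enoate | COC(=O)C(=[N+]=[N-])/C=C/O[Si](C)(C)C(C)(C)C
F3 | step 6 | methyl (1S,2R)-1-[(E)-2-(tert-butyldimethylsilyloxy)ethenyl]-2-ethoxy-2-[(1E)-2,6-dimethyl-5-oxohept-1-en-1-yl]cyclopropane-1-carboxylate | COC(=O)[C@]1(/C=C/O[Si](C)(C)C(C)(C)C)C[C@@]1(OCC)/C=C(\C)CCC(=O)C(C)C
F4 | step 9 | methyl (3R,4S)-3-(tert-butyldimethylsilyloxy)-4-methyl-4-(4-methyl-3-oxopentyl)-6-oxocyclohept-1-ene-1-carboxylate | O=C1C[C@](C)(CCC(=O)C(C)C)[C@H](O[Si](C)(C)C(C)(C)C)C=C(C(=O)OC)C1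
F5 | step 12 | (3R,3aS,4S,8R,8aS)-8-(tert-butyldimethylsilyloxy)-6-(chloromethyl)-8a-methyl-3-(propan-2-yl)-1,2,3,3a,4,5,8,8a-octahydroazulene-3,4-diol | O[C@H]2CC(CCl)=C[C@@H](O[Si](C)(C)C(C)(C)C)[C@@]3(C)CC[C@@](O)(C(C)C)[C@H]23
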